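The easy mistake in this flask is to put the charge of solid substrate into the rate law, when the target-forming step is written on the dissolved substrate.

solid substrate 1.5 M; reagent 2.25 M; time 1.0 min

    solid substrate ⇌ dissolved substrate, rate k1*(cs1 - [dissolved substrate]) while solid is left; crystals form when [dissolved substrate] > cs1 (cs1 = 1.1 M, k1 = 0.15 /s)
    dissolved substrate + reagent → target (k2 = 0.0097 /M/s)
    reagent → side product (k3 = 0.0031 /s)
    solid product ⇌ target, rate k4*(cs4 - [target]) while solid is left; crystals form when [target] > cs4 (cs4 = 0.58 M, k4 = 0.26 /s)
    reagent + target ⇌ idle adduct, settled at all times (K5 = 2.7 /M)
    2 reagent → self-condensation product (k6 = 0.0066 /M/s)

- what is said of target includes solid product and idle adduct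
- for a step with 2 of a species take k times the square, and two of it per event
- solid substrate, solid product is a solid; its amount is given per volume of the solution
- at the start none of the solid substrate is in solution
- dissolved substrate means what is dissolved; the solid is not counted in it
- run time (flask): 1.0 min

- how much target and solid product and idle adduct together there is at 1.0 min, in percent of the solid substrate charged
- concentration of dissolved substrate in solution at 1.0 min, in percent of saturation

**What does the dissolved substrate do first?** It fills towards saturation with a time constant of 6.67 s, which is shorter than the run. So I take c(dissolved substrate) as 1.1 M while solid lasts, and the target-forming step becomes pseudo-first-order in reagent.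

**Then what do you count?** Turnovers of that saturated pool. At full charge, reagent turns the pool over at 0.0218 /s, so the question is how long full charge effectively lasts.

**But the reagent does not stay at its charge. How long does it last?** It has a first-order loss of 0.0138 /s, through target and side product. Self-condensation starts faster, at 0.0297 /s. Integrating c(reagent) under both losses gives an effective time at full charge of 26.7 s, shorter than the run. The pool starts empty, so I subtract the lag. This gives 0.438, the turnover count, meaning how many times the saturated pool of dissolved substrate is converted into target during the run.

**Where is that weak?** I left the idle adduct out, and subtracting the lag is crude, so the count is a reckoning and not a bound.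

**And your answers?** The count gives 32.1 %. That is 0.482 M of target, more than the 0.400 M by which the charge exceeds saturation. So I expect the solid substrate to have dissolved by the end, and the dissolved substrate to be the charge minus the target in all its forms, 92.5 %.

The forecast gives 31 % and 94 %, and says “the solid runs out just before 1 min”. My yield stands 1.1 percentage points above it.

The simulation gives 31.1 % and 93.9 %. At 1.00 min this flask holds 0 % of its charge as solid substrate. Now take the neighbouring flask with 0.56 M of reagent, all else as charged. Its turnover count is 0.158, which means 11.6 % of the solid substrate charged. The simulated flask with that reagent charge holds 11.4 % of the solid substrate charged as target, all its forms counted.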